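## Structural features

The target is a bis-benzylic ether, ring A–CH2–O–CH2–ring B, with no stereocentre, so no stereocentres stand next to each other, and it has no ring other than the two benzene rings. Ring A is a 2,6-dibromo-3,4-dihydroxyphenyl unit that keeps one C–H (C5). Ring B is a fully substituted 2,3,6-tribromo-4,5-dihydroxyphenyl unit. Each benzylic carbon is flanked by two ortho bromines and stands para to a phenolic oxygen (O4 of its ring). The fragile points are three:
- the two catechols, which oxidise to o-quinones, most easily in base;
- the CH2–O–CH2 bridge, which can ionise through a quinone-methide-like cation once a para OH is free and acid or an alcohol solvent is present, and which BBr3 or hydrogenolysis would cut;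
- the five aryl bromides, which are open to reduction and metal insertion.

The real difficulty is regiochemical: five bromines must be placed on two similar catechol rings while C5 of ring A stays unbrominated, and four phenols must be unveiled at the end without harming the bridge. The plan uses the C3–C4–C5–C6 stretch of ring B: C4 and C5 carry adjacent oxygens and are flanked by the brominated C3 and C6. This is the pattern of an oxalyl unit set between the two α-carbons of a diester, with the ester groups standing where bromine is wanted; C1, C2 and the CH2O arm then come from a 3-substituted adipate.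

## Logic of the disconnections

18 ⇒ 16. The O–CH2OMe bonds of two acetals on ring A are the last bonds formed backwards. Ring A must travel as a base-stable, non-nucleophilic diether, because a free ring A catechol would be brominated at C5 and would not survive alkoxide, ozone or methoxide. Nothing is gained in skeleton; the cut only fixes the last operation. The demand is a cleavage that uses no protic acid, no alcohol solvent, no BBr3 and no hydrogen, so that the benzylic C–O bonds para to the freed oxygens stay intact.

16 ⇒ 15. The three C–Br bonds of ring B are cut: C2–Br back to C–H, C3–Br and C6–Br back to C–CO2H. Each of these carbons is ortho or para to a phenolic oxygen (C3 ortho to O4, C6 ortho to O5, C2 para to O5), so electrophilic bromine is directed to all three and displaces CO2 at the two carboxyl-bearing ones. The gain is that the bromines become the very carboxyl groups that make ring construction possible. The forward step must brominate ring B only, leave C5–H of ring A alone, and not expel the side chain by ipso attack at C1.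

15 ⇒ 14 ⇒ 12. No skeletal bond is cut; the acids become methyl esters and the benzene ring B is taken down by two hydrogens to the bis-enol of a cyclic 1,2-diketone flanked by two esters. This exposes ring B as a Claisen product. The forward demand is one two-electron oxidation and one ester hydrolysis, both without acid.

12 ⇒ 9 + 10. The C3–C4 and C5–C6 bonds of ring B are cut, which opens the ring and removes the two oxygen-bearing carbons as a two-carbon diester. This is the largest simplification in the plan: a hexasubstituted ring becomes an open-chain diester and a symmetrical C2 unit. The forward step must close a six-membered ring by two acyl transfers in competition with chain growth and with five-ring closure of 9 alone.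

9 ⇒ 8. The two ester carbons are joined to give the C=C of a cyclohexene, since a 3-substituted adipate is a cleaved 4-substituted cyclohexene. The ether is kept in place during this cut because a free hydroxymethyl adipate would lactonise. One oxidative cleavage in methanolic base stands for the ozonolysis, oxidation and esterification of a longer sequence. The forward step must oxidise the alkene and spare the benzylic ether, the acetals and ring A.

8 ⇒ 6 + 7. The benzylic C–O bond on the ring A side is cut. A benzylic bromide and a primary alkoxide are the natural partners, and the cut separates the whole ring A unit from a purchased alcohol. The forward demand is SN2 at a benzylic carbon that carries two ortho bromines, under base that the acetals tolerate.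

6 ⇒ 5 ⇒ 4 ⇒ 3. These are functional-group changes only: bromide from alcohol, alcohol from aldehyde, acetals from the free catechol. The bromide must be made under neutral conditions because the acetals are acid-labile.

3 ⇒ 2 ⇒ 1. The O–CH3 bond at O4 and then the two C–Br bonds of ring A are cut. In 1 the free OH at C3 directs to C2 (ortho) and C6 (para), while the methylated O4 activates C5 only weakly, so the ring A pattern follows from innate directing effects. The forward demands are a dibromination that stops at two bromines and a demethylation that leaves the aldehyde alone.

## Other disconnections considered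

Alternative 1: The cut removes the aromatic unsaturation of ring B and its three C–Br bonds at once and leads to the 4-substituted cyclohexane-1,2-dione A1, whose ring A is a diacetate. In the forward key step A1 would be treated with excess Br2 in NaOAc-buffered acetic acid. One equivalent aromatises the dione by α-bromination and loss of HBr, and three more fill C2, C3 and C6, giving the ring A diacetate A2 of the target.
- In its favour: every free position of ring B ends as C–Br, so there is no regiochemical question. One operation does the work of steps 9 to 11 of the chosen plan. The six-membered ring of A1 maps directly onto the ring of 7, so no ring has to be cleaved and rebuilt. The acetates also make ring A electron-poor, so C5–H of ring A is better shielded from bromine than by the acetals of the chosen route; on this point the alternative is the better one.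
- Against it: acetates cannot pass through an alkoxide etherification or any basic route to the dione, so a protecting-group exchange would be needed. Four equivalents of Br2 and five of HBr act in one pot on a diosphenol, with bromodienone and o-quinone stages where over-oxidation or C–C cleavage could start. The final deacetylation is a basic solvolysis on a para-hydroxybenzylic ether.
- Comparison: on structure and step economy the alternative is equal or better, perhaps two steps shorter if acetals were kept throughout. On mechanism the chosen plan separates the events into a classical C–C bond formation, one dehydrogenation under neutral conditions, and bromination of an aromatic ring whose carboxyl groups temper its oxidation and allow exact dosing of bromine. The chosen plan also keeps this alternative in reserve, since 12 can be decarboxylated to the acetal analogue of A1.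

Alternative 2: The cut is through C2–C3 and C4–C5 of ring A, a retro-(4+2) with re-insertion of CO2, and leads to the dibromopyrone A3 and di-tert-butoxyethyne A4. Forward, A3 and A4 would combine across pyrone C3 and C6; the bridged lactone loses CO2 and gives the fully protected ether A5.
- In its favour: the alkyne is symmetrical, so the ring A pattern is fixed by construction. Both ring A bromines arrive with the pyrone, so C5–H of ring A never meets electrophilic bromine; this is a better position than that of step 11 of the chosen plan. The route is convergent, with ring B prepared separately by ordinary arene bromination. The electron demand is reasonable, an electron-rich ynediether with an electron-poor dibromopyrone.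
- Against it: A3 is a densely substituted pyrone that would itself need a multi-step synthesis and an etherification on a pyrone-bound CH2. A4 is thermally labile, while pyrone–alkyne cycloadditions usually need heat. The two tert-butyl ethers and two acetals of A5 are all acid-cleaved, so the end-game risk to the bridge is the same as in the chosen plan, an equal point.
- Comparison: on certainty of substitution pattern the alternative is equal or better. On structure it builds the simpler ring A from scratch and leaves the hexasubstituted ring B to classical chemistry. On step economy it is likely longer in total, although more convergent. The chosen plan uses only cheap, robust ionic chemistry.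

Alternative 3: The cut removes the C2–Br and C6–Br bonds of ring A at a late stage and leads to the phenol A6, in which O3 of ring A is free and O4 is an acetal. Forward, two equivalents of N-bromosuccinimide would brominate ortho and para to the free OH and give A7.
- In its favour: it uses the same directing logic as step 1 of the chosen route. The benzylic electrophile for the ether synthesis carries no ortho bromines. Ring B is made by exhaustive bromination of a simple arene. The assembly is convergent, and its longest linear sequence should be the shortest of all plans; on step economy it is equal or better.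
- Against it: the two ring A oxygens must be differentiated, which costs protecting-group steps. The dibromination is run on the complete ether, where C2 lies between OH and the CH2O arm, the second bromination is slower than the first, and over-bromination at C5 or oxidation of the free phenol would cost advanced material. A7 again needs acid to remove three acetals, the same end-game risk as in the chosen plan.
- Comparison: on mechanism the two plans are equal, both relying on a free phenol to direct bromine. The chosen plan exercises that selectivity on a small molecule at the start, where an error is cheap. On structure the alternative builds no ring and is the more conventional, more practical answer; the chosen plan's distinct merit is that the ring B pattern is fixed by construction.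

Key step: step 8

Assumption: racemic 7 is used; its single stereocentre is carried as a racemate, together with the enolisable centres of 11 to 13, and vanishes when ring B is aromatised, so the achiral target needs no stereocontrol.

## Route

Step 1
Reactants: 1 isovanillin (3-hydroxy-4-methoxybenzaldehyde)
Product: 2 2,6-dibromo-3-hydroxy-4-methoxybenzaldehyde
Conditions: Br2 (2.2 equiv), NaOAc, AcOH, rt → 40 °C
Reagents that add atoms: bromine, BrBr
Why: Electrophilic aromatic bromination; the free 3-OH directs to its ortho (C2) and para (C6) positions, whereas C5 is only ortho to the weaker OMe donor and meta to OH, so two equivalents should stop at the 2,6-dibromide, with NaOAc buffering the HBr.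

Step 2
Reactants: 2 2,6-dibromo-3-hydroxy-4-methoxybenzaldehyde
Product: 3 2,6-dibromo-3,4-dihydroxybenzaldehyde
Conditions: BBr3, CH2Cl2, −78 °C → rt; H2O
Reagents that add atoms: none
Why: Lewis-acid cleavage of an aryl methyl ether by BBr3 (aryloxyborane plus bromomethane, hydrolysed on work-up); the aldehyde and the aryl bromides should be untouched.

Step 3
Reactants: 3 2,6-dibromo-3,4-dihydroxybenzaldehyde
Product: 4 2,6-dibromo-3,4-bis(methoxymethoxy)benzaldehyde
Conditions: MOMCl (3 equiv), i-Pr2NEt, CH2Cl2, 0 °C → rt
Reagents that add atoms: chloromethyl methyl ether, COCCl
Why: Base-mediated O-alkylation of both phenols gives acetals that tolerate hydride, alkoxide, ozone, methoxide, hydroxide and buffered bromine in the later steps; the small electrophile should reach O3 although it is flanked by bromine.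

Step 4
Reactants: 4 2,6-dibromo-3,4-bis(methoxymethoxy)benzaldehyde
Product: 5 [2,6-dibromo-3,4-bis(methoxymethoxy)phenyl]methanol
Conditions: NaBH4, THF/MeOH, 0 °C
Reagents that add atoms: none
Why: Borohydride reduction of an aryl aldehyde to the benzylic alcohol; aryl bromides and acetals are inert.

Step 5
Reactants: 5 [2,6-dibromo-3,4-bis(methoxymethoxy)phenyl]methanol
Product: 6 1,3-dibromo-2-(bromomethyl)-4,5-bis(methoxymethoxy)benzene
Conditions: CBr4, PPh3, CH2Cl2, 0 °C
Reagents that add atoms: carbon tetrabromide, BrC(Br)(Br)Br
Why: Appel bromination (bromide displaces the alkoxyphosphonium group) runs under essentially neutral conditions and is chosen over PBr3 or HBr so that the acid-labile acetals survive.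

Step 6
Reactants: 6 1,3-dibromo-2-(bromomethyl)-4,5-bis(methoxymethoxy)benzene; 7 (cyclohex-3-en-1-yl)methanol (racemic)
Product: 8 1,3-dibromo-2-{[(cyclohex-3-en-1-yl)methoxy]methyl}-4,5-bis(methoxymethoxy)benzene (racemic)
Conditions: 7 (1.2 equiv), NaH, THF/DMF, 0 °C; then 6, n-Bu4NI (cat.), rt
Reagents that add atoms: none
Why: Williamson ether synthesis; the unhindered primary alkoxide of 7 displaces the benzylic bromide by SN2, which the two ortho bromines slow but do not prevent (2,6-dihalobenzyl ethers are made in this way); the stereocentre of 7 is not touched and stays racemic.

Step 7
Reactants: 8 1,3-dibromo-2-{[(cyclohex-3-en-1-yl)methoxy]methyl}-4,5-bis(methoxymethoxy)benzene (racemic)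
Product: 9 dimethyl 3-({[2,6-dibromo-3,4-bis(methoxymethoxy)phenyl]methoxy}methyl)hexanedioate (racemic)
Conditions: O3, NaOH (2.5 M in MeOH), CH2Cl2, −78 °C
Reagents that add atoms: ozone, [O-][O+]=O; methanol, CO
Why: Ozonolysis in methanolic NaOH (Marshall-type oxidative cleavage): the carbonyl oxide and aldehyde termini are trapped by methanol, and the methoxy hydroperoxide and hemiacetal are converted in the flask into methyl esters, so the cyclohexene should give the 3-substituted adipate in one operation; the ether is installed first because a free hydroxymethyl adipate would lactonise.

Step 8
Reactants: 9 dimethyl 3-({[2,6-dibromo-3,4-bis(methoxymethoxy)phenyl]methoxy}methyl)hexanedioate (racemic); 10 dimethyl oxalate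
Product: 12 dimethyl 5-({[2,6-dibromo-3,4-bis(methoxymethoxy)phenyl]methoxy}methyl)-2,3-dioxocyclohexane-1,4-dicarboxylate (mixture of diastereomers/enol forms), via open-chain oxalyl adipate 11 (not isolated)
Conditions: 10 (1.05 equiv), NaOMe (2.5 equiv), THF/MeOH, 0 °C → rt → 50 °C; AcOH
Reagents that add atoms: none
Why: This is a crossed double Claisen condensation (oxalate acylation followed by a Dieckmann-type closure), the classical route from dialkyl adipates and dialkyl oxalates to dialkyl 2,3-dioxocyclohexane-1,4-dicarboxylates. Methoxide forms the ester enolate of 9, most readily at C5, the α-carbon remote from the branch; it adds to 10, the most electrophilic ester present and one that cannot enolise, and loss of methoxide gives 11 with the bond that becomes C3–C4 of ring B. The enolate at C2 of the adipate chain then attacks the remaining oxalyl ester carbonyl in a 6-exo-trig closure that forms the bond that becomes C5–C6 of ring B and closes the only new ring. Every acyl transfer is reversible, and the sequence is drawn to 12 because both of its β-keto ester units are deprotonated, so that 12 leaves the equilibria as a disodium bis-enolate. This sink, the 1:1 ratio of 9 to 10, the low starting temperature (oxalylation outruns the five-ring Dieckmann closure of 9 alone, which is reversible) and the ease of six-ring formation are what should secure cyclisation over chain growth or twofold oxalylation. The order in which the two α-carbons react is immaterial, since both ester-bearing carbons end as C–Br. No stereocentre needs control: C1 and C4 of 12 are enolised, and the racemic centre at C5 disappears in step 9. The ether oxygen sits on a carbon γ to one enolate carbon and δ to the other, so neither enolate has a β-leaving group, and the aryl bromides and acetals do not react with methoxide.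

Step 9
Reactants: 12 dimethyl 5-({[2,6-dibromo-3,4-bis(methoxymethoxy)phenyl]methoxy}methyl)-2,3-dioxocyclohexane-1,4-dicarboxylate
Product: 14 dimethyl 5-({[2,6-dibromo-3,4-bis(methoxymethoxy)phenyl]methoxy}methyl)-2,3-dihydroxybenzene-1,4-dicarboxylate, via 1-bromo diketo diester 13 (not isolated)
Conditions: NBS (1.05 equiv), CH2Cl2, 0 °C; then DBU (2.5 equiv), 0 °C → rt
Reagents that add atoms: none
Why: Halogenation–dehydrohalogenation aromatisation of a cyclic β-keto ester: NBS brominates an enol carbon of the bis-enol (the less hindered C1 is drawn; the C4 isomer converges), DBU removes HBr across C1–C6 and the dienone tautomerises to the catechol diester. No acid is set free, so the acetals are safe, and stray bromination of the single ring B C–H would be harmless because that carbon is brominated in step 11.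

Step 10
Reactants: 14 dimethyl 5-({[2,6-dibromo-3,4-bis(methoxymethoxy)phenyl]methoxy}methyl)-2,3-dihydroxybenzene-1,4-dicarboxylate
Product: 15 5-({[2,6-dibromo-3,4-bis(methoxymethoxy)phenyl]methoxy}methyl)-2,3-dihydroxybenzene-1,4-dicarboxylic acid
Conditions: NaOH (6 equiv), H2O/1,4-dioxane, 60 °C, N2; then 1 M HCl to pH 3, 0 °C
Reagents that add atoms: sodium hydroxide (hydroxide oxygen of each CO2H), [Na+].[OH-]
Why: Saponification (acyl–oxygen cleavage by hydroxide) of the two salicylate-type esters; under nitrogen the electron-poor catecholate should be stable, the acetals and the bridge tolerate aqueous alkali at moderate temperature, and brief cold acidification frees the diacid without cleaving the acetals.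

Step 11
Reactants: 15 5-({[2,6-dibromo-3,4-bis(methoxymethoxy)phenyl]methoxy}methyl)-2,3-dihydroxybenzene-1,4-dicarboxylic acid
Product: 16 3,4,6-tribromo-5-({[2,6-dibromo-3,4-bis(methoxymethoxy)phenyl]methoxy}methyl)benzene-1,2-diol
Conditions: Br2 (3.05 equiv), NaOAc, AcOH/H2O, 0 °C; then NaHSO3 (aq)
Reagents that add atoms: bromine, BrBr
Why: Electrophilic bromination of a phenol with ipso-bromodecarboxylation, as in the conversion of salicylic acid into tribromophenol: the ring B C–H para to a phenolic OH is substituted directly, and at the two carboxyl-bearing carbons (each ortho to an OH) bromine adds ipso and the dienone rearomatises by loss of CO2. Ring A is an acetal-protected dibromoarene whose only C–H is flanked by bromine and should react far more slowly than the phenolic ring B, so three equivalents at 0 °C should be consumed by ring B alone; bisulfite returns any o-quinone to the catechol.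

Step 12
Reactants: 16 3,4,6-tribromo-5-({[2,6-dibromo-3,4-bis(methoxymethoxy)phenyl]methoxy}methyl)benzene-1,2-diol
Product: 18 3,4,6-tribromo-5-{[(2,6-dibromo-3,4-dihydroxyphenyl)methoxy]methyl}benzene-1,2-diol (target), via tetrakis(trimethylsilyl) ether 17 (not isolated)
Conditions: TMSOTf (6 equiv), 2,2'-bipyridyl (9 equiv), CH3CN, 0 °C → rt; then H2O
Reagents that add atoms: none
Why: Cleavage of aryl methoxymethyl ethers by TMSOTf buffered with 2,2'-bipyridyl converts ArOCH2OMe directly into ArOSiMe3 (the ring B phenols are silylated as well), and water alone then frees the four phenols. No protic acid or alcohol solvent meets the para-hydroxybenzylic ether, so solvolysis of the bridge should be avoided.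

## Compound list

1 | isovanillin (3-hydroxy-4-methoxybenzaldehyde) | COc1ccc(C=O)cc1O | starting material
2 | 2,6-dibromo-3-hydroxy-4-methoxybenzaldehyde | COc1cc(Br)c(C=O)c(Br)c1O | intermediate
3 | 2,6-dibromo-3,4-dihydroxybenzaldehyde | Oc1cc(Br)c(C=O)c(Br)c1O | intermediate
4 | 2,6-dibromo-3,4-bis(methoxymethoxy)benzaldehyde | COCOc1cc(Br)c(C=O)c(Br)c1OCOC | intermediate
5 | [2,6-dibromo-3,4-bis(methoxymethoxy)phenyl]methanol | COCOc1cc(Br)c(CO)c(Br)c1OCOC | intermediate
6 | 1,3-dibromo-2-(bromomethyl)-4,5-bis(methoxymethoxy)benzene | COCOc1cc(Br)c(CBr)c(Br)c1OCOC | intermediate
7 | (cyclohex-3-en-1-yl)methanol (racemic) | OCC1CCC=CC1 | starting material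
8 | 1,3-dibromo-2-{[(cyclohex-3-en-1-yl)methoxy]methyl}-4,5-bis(methoxymethoxy)benzene (racemic) | COCOc1cc(Br)c(COCC2CCC=CC2)c(Br)c1OCOC | intermediate
9 | dimethyl 3-({[2,6-dibromo-3,4-bis(methoxymethoxy)phenyl]methoxy}methyl)hexanedioate (racemic) | COC(=O)CCC(COCc1c(Br)cc(OCOC)c(OCOC)c1Br)CC(=O)OC | intermediate
10 | dimethyl oxalate | COC(=O)C(=O)OC | starting material
11 | dimethyl 5-({[2,6-dibromo-3,4-bis(methoxymethoxy)phenyl]methoxy}methyl)-3-(methoxycarbonyl)-2-oxoheptanedioate (open-chain mono-adduct, diastereomer mixture, not isolated) | COC(=O)C(=O)C(C(=O)OC)CC(COCc1c(Br)cc(OCOC)c(OCOC)c1Br)CC(=O)OC | intermediate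
12 | dimethyl 5-({[2,6-dibromo-3,4-bis(methoxymethoxy)phenyl]methoxy}methyl)-2,3-dioxocyclohexane-1,4-dicarboxylate (mixture of diastereomers/enol forms) | COC(=O)C1CC(COCc2c(Br)cc(OCOC)c(OCOC)c2Br)C(C(=O)OC)C(=O)C1=O | intermediate
13 | dimethyl 1-bromo-5-({[2,6-dibromo-3,4-bis(methoxymethoxy)phenyl]methoxy}methyl)-2,3-dioxocyclohexane-1,4-dicarboxylate (diastereomer mixture, not isolated) | COC(=O)C1(Br)CC(COCc2c(Br)cc(OCOC)c(OCOC)c2Br)C(C(=O)OC)C(=O)C1=O | intermediate
14 | dimethyl 5-({[2,6-dibromo-3,4-bis(methoxymethoxy)phenyl]methoxy}methyl)-2,3-dihydroxybenzene-1,4-dicarboxylate | COC(=O)c1cc(COCc2c(Br)cc(OCOC)c(OCOC)c2Br)c(C(=O)OC)c(O)c1O | intermediate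
15 | 5-({[2,6-dibromo-3,4-bis(methoxymethoxy)phenyl]methoxy}methyl)-2,3-dihydroxybenzene-1,4-dicarboxylic acid | OC(=O)c1cc(COCc2c(Br)cc(OCOC)c(OCOC)c2Br)c(C(=O)O)c(O)c1O | intermediate
16 | 3,4,6-tribromo-5-({[2,6-dibromo-3,4-bis(methoxymethoxy)phenyl]methoxy}methyl)benzene-1,2-diol | COCOc1cc(Br)c(COCc2c(Br)c(O)c(O)c(Br)c2Br)c(Br)c1OCOC | intermediate
17 | tetrakis(O-trimethylsilyl) ether of 18 (all four phenolic oxygens silylated, not isolated) | C[Si](C)(C)Oc1cc(Br)c(COCc2c(Br)c(O[Si](C)(C)C)c(O[Si](C)(C)C)c(Br)c2Br)c(Br)c1O[Si](C)(C)C | intermediate
18 | 3,4,6-tribromo-5-{[(2,6-dibromo-3,4-dihydroxyphenyl)methoxy]methyl}benzene-1,2-diol | Oc1cc(Br)c(COCc2c(Br)c(O)c(O)c(Br)c2Br)c(Br)c1O | target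

## Step count and risks

Total step count: 12. Longest linear sequence: 12 steps, from 1 to 18; 7 and 10 are purchased.

Least certain steps:

Step 8 (key step). Chain growth between two molecules of 9, twofold oxalylation, or five-ring Dieckmann closure of 9 alone may compete with the six-ring closure. Enolisation at the α-carbon next to the branch may be slow, and adventitious hydroxide may hydrolyse an ester and start a retro-Claisen. Fallback: from 9 the two events are separated. Mono-oxalylation with one equivalent each of NaOMe and 10 in Et2O at 0 °C, where the sodium enolate of the oxalyl ester separates and second reaction is held back, would give after AcOH the isolated 11 together with its regioisomer dimethyl 4-({[2,6-dibromo-3,4-bis(methoxymethoxy)phenyl]methoxy}methyl)-3-(methoxycarbonyl)-2-oxoheptanedioate F1. The mixture is then closed in a separate Dieckmann step at high dilution (NaOMe, toluene, 80 °C, methanol distilled off); both isomers converge, and the route is rejoined at 12.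

Step 7. The protocol needs surplus ozone, which may oxidise the benzylic ether CH2, an acetal C–H or ring A. The transient dialdehyde may also undergo base-induced intramolecular aldol condensation before it is oxidised. Fallback: from 8 the oxidation is done in stages. Reductive ozonolysis stopped at the first excess of ozone (O3, CH2Cl2/MeOH, −78 °C; PPh3) would give 3-({[2,6-dibromo-3,4-bis(methoxymethoxy)phenyl]methoxy}methyl)hexanedial F2. Pinnick oxidation (NaClO2, NaH2PO4, 2-methylbut-2-ene, t-BuOH/H2O) would give 3-({[2,6-dibromo-3,4-bis(methoxymethoxy)phenyl]methoxy}methyl)hexanedioic acid F3, and O-methylation (MeI, K2CO3, DMF) comes back to the route at 9.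

Step 10. Hydrolysis of the ester that lies between the OH and the CH2O arm may be slow. Forcing alkali may then expel the benzylic alkoxide through a quinone methide, or oxidise the catecholate. Fallback: from 14 the O–CH3 bonds are cut and the hindered carbonyl is left alone: LiI in refluxing EtOAc (SN2 at the methyl group), then dilute acid, comes back at 15 and makes no new compound.

Step 11. Bromine may attack ipso at the carbon that carries the CH2O arm (para to an OH) with loss of the side chain. Surplus bromine may substitute C5–H of ring A or oxidise the catechol to the o-quinone, and the second decarboxylation may stall at a bromo acid. Fallback: from 12 both ester groups are removed before aromatisation. Krapcho dealkoxycarbonylation (LiCl, wet DMSO, 130 °C) would give 4-({[2,6-dibromo-3,4-bis(methoxymethoxy)phenyl]methoxy}methyl)cyclohexane-1,2-dione F4. Br2 (4 equiv) with NaOAc in AcOH, 0 °C → rt, should then aromatise the diosphenol and brominate the three free ring positions, coming back to the route at 16.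

Step 12. Cleavage of the acetal at O3, which is flanked by bromine, may be incomplete. The Lewis acid may ionise a benzylic C–O bond of the bridge, and the two free catechols may oxidise in air during work-up. Fallback: from 16 ring B is capped first (Ac2O, pyridine, 0 °C) to give 3,4,6-tribromo-5-({[2,6-dibromo-3,4-bis(methoxymethoxy)phenyl]methoxy}methyl)-1,2-phenylene diacetate F5, so that ring B can neither be oxidised nor assist loss of the ether oxygen. The two acetals are then hydrolysed with dilute HCl in THF/H2O at rt to give 3,4,6-tribromo-5-{[(2,6-dibromo-3,4-dihydroxyphenyl)methoxy]methyl}-1,2-phenylene diacetate F6. The acetates are removed by hydrazinolysis (N2H4·H2O, THF, 0 °C), which reaches 18.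

## Further compounds

F1 | step 8 | dimethyl 4-({[2,6-dibromo-3,4-bis(methoxymethoxy)phenyl]methoxy}methyl)-3-(methoxycarbonyl)-2-oxoheptanedioate | COC(=O)C(=O)C(C(=O)OC)C(COCc1c(Br)cc(OCOC)c(OCOC)c1Br)CCC(=O)OC
F2 | step 7 | 3-({[2,6-dibromo-3,4-bis(methoxymethoxy)phenyl]methoxy}methyl)hexanedial | O=CCCC(COCc1c(Br)cc(OCOC)c(OCOC)c1Br)CC=O
F3 | step 7 | 3-({[2,6-dibromo-3,4-bis(methoxymethoxy)phenyl]methoxy}methyl)hexanedioic acid | OC(=O)CCC(COCc1c(Br)cc(OCOC)c(OCOC)c1Br)CC(=O)O
F0 | step 10 | none | none
F4 | step 11 | 4-({[2,6-dibromo-3,4-bis(methoxymethoxy)phenyl]methoxy}methyl)cyclohexane-1,2-dione | COCOc1cc(Br)c(COCC2CCC(=O)C(=O)C2)c(Br)c1OCOC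
F5 | step 12 | 3,4,6-tribromo-5-({[2,6-dibromo-3,4-bis(methoxymethoxy)phenyl]methoxy}methyl)-1,2-phenylene diacetate | COCOc1cc(Br)c(COCc2c(Br)c(OC(C)=O)c(OC(C)=O)c(Br)c2Br)c(Br)c1OCOC
F6 | step 12 | 3,4,6-tribromo-5-{[(2,6-dibromo-3,4-dihydroxyphenyl)methoxy]methyl}-1,2-phenylene diacetate | Oc1cc(Br)c(COCc2c(Br)c(OC(C)=O)c(OC(C)=O)c(Br)c2Br)c(Br)c1O
A1 | alternative 1 | 3,5-dibromo-4-{[(3,4-dioxocyclohexyl)methoxy]methyl}-1,2-phenylene diacetate | CC(=O)Oc1cc(Br)c(COCC2CCC(=O)C(=O)C2)c(Br)c1OC(C)=O
A2 | alternative 1 | 3,5-dibromo-4-{[(2,3,6-tribromo-4,5-dihydroxyphenyl)methoxy]methyl}-1,2-phenylene diacetate | Oc1c(O)c(Br)c(COCc2c(Br)cc(OC(C)=O)c(OC(C)=O)c2Br)c(Br)c1Br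
A3 | alternative 2 | 3,5-dibromo-4-({[2,3,6-tribromo-4,5-bis(methoxymethoxy)phenyl]methoxy}methyl)-2H-pyran-2-one | O=C1OC=C(Br)C(COCc2c(Br)c(OCOC)c(OCOC)c(Br)c2Br)=C1Br
A4 | alternative 2 | di-tert-butoxyethyne | CC(C)(C)OC#COC(C)(C)C
A5 | alternative 2 | 1,3,4-tribromo-2-{[(2,6-dibromo-3,4-di-tert-butoxyphenyl)methoxy]methyl}-5,6-bis(methoxymethoxy)benzene | CC(C)(C)Oc1cc(Br)c(COCc2c(Br)c(OCOC)c(OCOC)c(Br)c2Br)c(Br)c1OC(C)(C)C
A6 | alternative 3 | 2-(methoxymethoxy)-5-({[2,3,6-tribromo-4,5-bis(methoxymethoxy)phenyl]methoxy}methyl)phenol | COCOc1ccc(COCc2c(Br)c(OCOC)c(OCOC)c(Br)c2Br)cc1O
A7 | alternative 3 | 2,4-dibromo-6-(methoxymethoxy)-3-({[2,3,6-tribromo-4,5-bis(methoxymethoxy)phenyl]methoxy}methyl)phenol | COCOc1cc(Br)c(COCc2c(Br)c(OCOC)c(OCOC)c(Br)c2Br)c(Br)c1O
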